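The route rests on cutting C3a–C3 of the dihydrobenzofuran (O1, C2, C3, C3a, C4–C7, C7a). Because C3 is an unsubstituted CH2 flanking the oxygen-bearing stereocentre C2, the O1–C2–C3 fragment equals the O–CH–CH3 unit of lactic acid, and C3 can begin as a methyl group. A single Pd(0)/pivalate C(sp3)–H arylation then joins that methyl carbon to the brominated arene carbon and closes the five-membered ring while C2 stays untouched. Its substrate is an (S)-sec-alkyl 2-bromo-3,5-bis(MOM-oxy)phenyl ether in which the future isopropenyl group is stored as a TES-capped tertiary carbinol. Bromination and acylation at C7, alkene release, deprotection and methylene bridging to the pyrone at C5 complete the target.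

Key step: step 6

Remark on the chemistry: read from the SMILES, the target is (S) at C2 of the dihydrobenzofuran and (S) at the α-carbon of the acyl chain; since the aryl ether is made with inversion, the (R)-lactate is the antipode required, and the E/Z geometry of the silyl enol ether used for the pyrone is immaterial.

Step 1
Reactants: 1 phloroglucinol (benzene-1,3,5-triol)
Product: 2 3,5-bis(methoxymethoxy)phenol
Conditions: MOMCl (2.0 equiv), i-Pr2NEt (2.2 equiv), THF/DMF, 0 °C → rt; chromatography
Reagents that add atoms: chloromethyl methyl ether (MOMCl), COCCl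
Why: Statistical Williamson-type O-alkylation of a triphenol whose three hydroxyl groups are equivalent, so only the degree of alkylation has to be sorted out by chromatography and the mono- and tris-ethers can be recycled.

Step 2
Reactants: 2 3,5-bis(methoxymethoxy)phenol
Product: 3 2-bromo-3,5-bis(methoxymethoxy)phenol
Conditions: NBS (1.0 equiv), i-Pr2NH (10 mol %), CH2Cl2, −78 → −20 °C, dark
Reagents that add atoms: N-bromosuccinimide, O=C1CCC(=O)N1Br
Why: Secondary-amine-catalysed ortho-selective electrophilic bromination of a phenol, in which hydrogen bonding to the free OH steers bromine to the adjacent carbon, the para carbon is shielded by two flanking MOM ethers, and one equivalent of NBS at low temperature limits polybromination.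

Step 3
Reactants: 3 2-bromo-3,5-bis(methoxymethoxy)phenol; 4 methyl (R)-lactate
Product: 5 methyl (2S)-2-[2-bromo-3,5-bis(methoxymethoxy)phenoxy]propanoate
Conditions: PPh3, DIAD, THF, 0 °C → rt
Reagents that add atoms: none
Why: Mitsunobu etherification, in which the fairly acidic ortho-bromophenol displaces the phosphonium-activated secondary hydroxyl group by SN2 with inversion, turning the (R)-carbinol into the (S)-aryloxy stereocentre that becomes C2.

Step 4
Reactants: 5 methyl (2S)-2-[2-bromo-3,5-bis(methoxymethoxy)phenoxy]propanoate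
Product: 7 (3S)-3-[2-bromo-3,5-bis(methoxymethoxy)phenoxy]-2-methylbutan-2-ol, via methyl ketone 6 (not isolated)
Conditions: MeMgBr (3.0 equiv), THF, −40 → 0 °C; aqueous quench
Reagents that add atoms: methylmagnesium bromide, C[Mg]Br
Why: Double Grignard addition to the ester through ketone 6, in which carbonyl addition at low temperature outruns enolisation of the α-aryloxy carbonyl compounds so that the stereocentre is retained, while the aryl bromide and the MOM ethers are inert to MeMgBr.

Step 5
Reactants: 7 (3S)-3-[2-bromo-3,5-bis(methoxymethoxy)phenoxy]-2-methylbutan-2-ol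
Product: 8 triethyl{[(3S)-3-[2-bromo-3,5-bis(methoxymethoxy)phenoxy]-2-methylbutan-2-yl]oxy}silane
Conditions: TESOTf (1.2 equiv), 2,6-lutidine, CH2Cl2, −78 → 0 °C
Reagents that add atoms: triethylsilyl trifluoromethanesulfonate (TESOTf), CC[Si](CC)(CC)OS(=O)(=O)C(F)(F)F
Why: Silylation of a hindered tertiary alcohol with a silyl triflate and a non-nucleophilic pyridine base, where a small excess at low temperature reacts with the hydroxyl group well before the aryl MOM acetals are attacked.

Step 6
Reactants: 8 triethyl{[(3S)-3-[2-bromo-3,5-bis(methoxymethoxy)phenoxy]-2-methylbutan-2-yl]oxy}silane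
Product: 9 (2S)-4,6-bis(methoxymethoxy)-2-[2-(triethylsilyloxy)propan-2-yl]-2,3-dihydro-1-benzofuran
Conditions: Pd(OAc)2 (5 mol %), PCy3·HBF4 (10 mol %), PivOH (30 mol %), Cs2CO3 (1.5 equiv), mesitylene, 140 °C, argon
Reagents that add atoms: none
Why: Oxidative addition of the C3a–Br bond to Pd(0)/PCy3 and exchange of bromide for pivalate give an arylpalladium pivalate that cleaves one C–H bond of the methyl group on C2 by concerted metalation–deprotonation, and C(sp2)–C(sp3) reductive elimination from the resulting palladacycle (Pd, C3a, C7a, O1, C2, C3) forms C3a–C3 while carbonate regenerates pivalate. The closest known reactions are the Pd(0)/pivalate alkane arylations of 2-haloaryl tert-alkyl ethers to 2,2-dialkyl-2,3-dihydrobenzofurans and of N-sec-alkyl-2-haloanilides to 2-substituted indolines, the latter showing that a methine carbon next to the reacting methyl group is tolerated. The five-membered ring O1–C2–C3–C3a–C7a is closed by contraction of a six-membered palladacycle, formally a 5-exo closure in which the broken C–H bond lies outside the new ring. No stereocentre is created and C2 keeps the (S) configuration set in step 3, because none of its four bonds is broken and its hydrogen cannot reach a syn-coplanar alignment with palladium inside the chelate, which suppresses β-hydride elimination. The step needs site selectivity for the C2-methyl group over the two carbinol methyl groups and the terminal methyl of the C4 MOM ether, which would demand seven-membered palladacycles, and over the OCH2O and C2–H bonds, which are non-primary and would demand strained five-membered ones. The bulky CMe2(OTES) neighbour stands in for the missing gem-dialkyl effect by turning the sec-alkyl group out of the arene plane towards palladium, and its silyl cap shuts off C–O coupling of a free alkoxide and the Heck closure that a free isopropenyl group would undergo.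

Step 7
Reactants: 9 (2S)-4,6-bis(methoxymethoxy)-2-[2-(triethylsilyloxy)propan-2-yl]-2,3-dihydro-1-benzofuran
Product: 10 (2S)-7-bromo-4,6-bis(methoxymethoxy)-2-[2-(triethylsilyloxy)propan-2-yl]-2,3-dihydro-1-benzofuran
Conditions: NBS (1.0 equiv), CH2Cl2, −78 → 0 °C, dark
Reagents that add atoms: N-bromosuccinimide, O=C1CCC(=O)N1Br
Why: Electrophilic aromatic bromination in which C5 is buried between two freely rotating MOM ethers whereas C7 is flanked by the tied-back ring oxygen O1, the same steric bias that sends NBS to C8 of 5,7-dialkoxychromans, and one equivalent at low temperature avoids dibromination.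

Step 8
Reactants: 10 (2S)-7-bromo-4,6-bis(methoxymethoxy)-2-[2-(triethylsilyloxy)propan-2-yl]-2,3-dihydro-1-benzofuran
Product: 11 2-[(2S)-7-bromo-4,6-bis(methoxymethoxy)-2,3-dihydro-1-benzofuran-2-yl]propan-2-ol
Conditions: HF·pyridine, pyridine, THF, 0 °C → rt
Reagents that add atoms: none
Why: Fluoride-induced Si–O cleavage driven by the strong Si–F bond, carried out with pyridine-buffered HF that leaves the aryl MOM ethers and the aryl bromide intact.

Step 9
Reactants: 11 2-[(2S)-7-bromo-4,6-bis(methoxymethoxy)-2,3-dihydro-1-benzofuran-2-yl]propan-2-ol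
Product: 13 (2S)-7-bromo-4,6-bis(methoxymethoxy)-2-(prop-1-en-2-yl)-2,3-dihydro-1-benzofuran, via chlorosulfite ester 12 (not isolated)
Conditions: SOCl2 (1.3 equiv), pyridine, CH2Cl2, −20 → 0 °C
Reagents that add atoms: thionyl chloride, O=S(Cl)Cl (its atoms stay in 12 only)
Why: Dehydration of a tertiary alcohol through chlorosulfite 12 and pyridine-induced E2 elimination, the classical passage from 2-(2-hydroxypropan-2-yl)- to 2-isopropenyl-2,3-dihydrobenzofurans, in which six accessible methyl hydrogens compete with one hindered C2–H, no free cation arises that could shift hydride from C2, and the basic medium prevents migration of the alkene towards the aromatic benzofuran.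

Step 10
Reactants: 14 (S)-2-methylbutanoic acid
Product: 16 (2S)-N-methoxy-N,2-dimethylbutanamide, via acyl imidazole 15 (not isolated)
Conditions: CDI (1.1 equiv), CH2Cl2, 0 °C → rt; then MeNH(OMe)·HCl (1.2 equiv), rt
Reagents that add atoms: 1,1'-carbonyldiimidazole, O=C(n1ccnc1)n1ccnc1 (imidazolyl group of 15 only); N,O-dimethylhydroxylamine hydrochloride, CNOC.Cl
Why: Weinreb amide formation by CDI activation through acyl imidazole 15, which needs neither strong base nor a ketene-prone acid chloride, so the α-stereocentre of the acid is retained.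

Step 11
Reactants: 13 (2S)-7-bromo-4,6-bis(methoxymethoxy)-2-(prop-1-en-2-yl)-2,3-dihydro-1-benzofuran; 16 (2S)-N-methoxy-N,2-dimethylbutanamide
Product: 18 (2S)-1-[(2S)-4,6-bis(methoxymethoxy)-2-(prop-1-en-2-yl)-2,3-dihydro-1-benzofuran-7-yl]-2-methylbutan-1-one, via aryllithium 17 (not isolated)
Conditions: n-BuLi (1.05 equiv), THF, −78 °C; then 16 (1.2 equiv), −78 → −20 °C; AcOH/THF quench at −78 °C
Reagents that add atoms: n-butyllithium, [Li]CCCC (lithium of 17 only)
Why: Bromine–lithium exchange followed by Weinreb ketone synthesis, in which exchange at −78 °C is faster than any deprotonation, aryllithium 17 is stabilised by O1 and the C6 MOM ether, and the chelated tetrahedral adduct releases the ketone only on the cold acidic quench, which prevents over-addition and keeps the (S)-α-stereocentre away from base.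

Step 12
Reactants: 18 (2S)-1-[(2S)-4,6-bis(methoxymethoxy)-2-(prop-1-en-2-yl)-2,3-dihydro-1-benzofuran-7-yl]-2-methylbutan-1-one
Product: 19 (2S)-1-[(2S)-4,6-dihydroxy-2-(prop-1-en-2-yl)-2,3-dihydro-1-benzofuran-7-yl]-2-methylbutan-1-one
Conditions: conc HCl (cat), MeOH (dilute), rt → 40 °C
Reagents that add atoms: none
Why: Acid-catalysed acetal exchange (MOM cleavage) under conditions that prenyl-type alkenes on phloroglucinol nuclei tolerate, where the isopropenyl group is further deactivated towards protonation by the allylic C2–O1 bond, methanol carries the formaldehyde unit away as its acetal, and the hindered ketone enolises too slowly to epimerise.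

Step 13
Reactants: 20 pentan-3-one
Product: 21 3-(trimethylsilyloxy)pent-2-ene (E/Z mixture)
Conditions: TMSOTf (1.1 equiv), Et3N (1.3 equiv), CH2Cl2, 0 °C; distillation
Reagents that add atoms: trimethylsilyl trifluoromethanesulfonate (TMSOTf), C[Si](C)(C)OS(=O)(=O)C(F)(F)F
Why: Soft enolisation and O-silylation of a symmetrical ketone, for which no regiochemical question exists.

Step 14
Reactants: 21 3-(trimethylsilyloxy)pent-2-ene; 22 malonyl dichloride
Product: 24 6-ethyl-4-hydroxy-5-methyl-2H-pyran-2-one, via diketo acid chloride 23 (not isolated)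
Conditions: Et2O, −78 °C → rt
Reagents that add atoms: none
Why: C-acylation of the silyl enol ether by one acyl chloride group gives 23, whose enolised ethyl ketone closes onto the second acyl chloride in a six-membered lactonisation, the known one-flask route from silyl enol ethers and malonyl dichloride to 4-hydroxy-2-pyrones.

Step 15
Reactants: 24 6-ethyl-4-hydroxy-5-methyl-2H-pyran-2-one; 19 (2S)-1-[(2S)-4,6-dihydroxy-2-(prop-1-en-2-yl)-2,3-dihydro-1-benzofuran-7-yl]-2-methylbutan-1-one
Product: 27 3-({(2S)-4,6-dihydroxy-7-[(2S)-2-methylbutanoyl]-2-(prop-1-en-2-yl)-2,3-dihydro-1-benzofuran-5-yl}methyl)-6-ethyl-4-hydroxy-5-methyl-2H-pyran-2-one (target CNP0261501.1), via Mannich base 25 (not isolated), via pyrone methide 26 (not isolated)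
Conditions: 24, Me2N=CH2+ I− (1.0 equiv), CHCl3, rt; then 19 (1.0 equiv), rt → 45 °C
Reagents that add atoms: Eschenmoser's salt (N,N-dimethylmethyleneiminium iodide), C=[N+](C)C.[I-]
Why: Mannich/retro-Michael/Michael sequence (carba-Betti-type methylene bridging) known for joining 4-hydroxy-2-pyrones to acylphloroglucinols, in which the pyrone is aminomethylated at its only nucleophilic carbon C3 to give 25, loss of dimethylamine gives methide 26, and 19 attacks through C5, its only free ring carbon, under conditions that touch neither stereocentre nor the alkene.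

Compound list
1 | phloroglucinol (benzene-1,3,5-triol) | Oc1cc(O)cc(O)c1 | starting material
2 | 3,5-bis(methoxymethoxy)phenol | COCOc1cc(O)cc(OCOC)c1 | intermediate
3 | 2-bromo-3,5-bis(methoxymethoxy)phenol | COCOc1cc(O)c(Br)c(OCOC)c1 | intermediate
4 | methyl (R)-lactate | C[C@@H](O)C(=O)OC | starting material
5 | methyl (2S)-2-[2-bromo-3,5-bis(methoxymethoxy)phenoxy]propanoate | COC(=O)[C@@H](Oc1cc(OCOC)cc(OCOC)c1Br)C | intermediate
6 | (3S)-3-[2-bromo-3,5-bis(methoxymethoxy)phenoxy]butan-2-one (not isolated) | CC(=O)[C@@H](Oc1cc(OCOC)cc(OCOC)c1Br)C | intermediate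
7 | (3S)-3-[2-bromo-3,5-bis(methoxymethoxy)phenoxy]-2-methylbutan-2-ol | CC(C)(O)[C@@H](Oc1cc(OCOC)cc(OCOC)c1Br)C | intermediate
8 | triethyl{[(3S)-3-[2-bromo-3,5-bis(methoxymethoxy)phenoxy]-2-methylbutan-2-yl]oxy}silane (key-step precursor) | CC(C)(O[Si](CC)(CC)CC)[C@@H](Oc1cc(OCOC)cc(OCOC)c1Br)C | intermediate
9 | (2S)-4,6-bis(methoxymethoxy)-2-[2-(triethylsilyloxy)propan-2-yl]-2,3-dihydro-1-benzofuran (key-step product) | CC(C)(O[Si](CC)(CC)CC)[C@@H]1Cc2c(OCOC)cc(OCOC)cc2O1 | intermediate
10 | (2S)-7-bromo-4,6-bis(methoxymethoxy)-2-[2-(triethylsilyloxy)propan-2-yl]-2,3-dihydro-1-benzofuran | CC(C)(O[Si](CC)(CC)CC)[C@@H]1Cc2c(OCOC)cc(OCOC)c(Br)c2O1 | intermediate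
11 | 2-[(2S)-7-bromo-4,6-bis(methoxymethoxy)-2,3-dihydro-1-benzofuran-2-yl]propan-2-ol | CC(C)(O)[C@@H]1Cc2c(OCOC)cc(OCOC)c(Br)c2O1 | intermediate
12 | chlorosulfite ester of 11 (not isolated) | CC(C)(OS(=O)Cl)[C@@H]1Cc2c(OCOC)cc(OCOC)c(Br)c2O1 | intermediate
13 | (2S)-7-bromo-4,6-bis(methoxymethoxy)-2-(prop-1-en-2-yl)-2,3-dihydro-1-benzofuran | C=C(C)[C@@H]1Cc2c(OCOC)cc(OCOC)c(Br)c2O1 | intermediate
14 | (S)-2-methylbutanoic acid | OC(=O)[C@@H](C)CC | starting material
15 | 1-[(2S)-2-methylbutanoyl]imidazole (not isolated) | O=C([C@@H](C)CC)n1ccnc1 | intermediate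
16 | (2S)-N-methoxy-N,2-dimethylbutanamide | CON(C)C(=O)[C@@H](C)CC | intermediate
17 | [(2S)-4,6-bis(methoxymethoxy)-2-(prop-1-en-2-yl)-2,3-dihydro-1-benzofuran-7-yl]lithium (not isolated) | C=C(C)[C@@H]1Cc2c(OCOC)cc(OCOC)c([Li])c2O1 | intermediate
18 | (2S)-1-[(2S)-4,6-bis(methoxymethoxy)-2-(prop-1-en-2-yl)-2,3-dihydro-1-benzofuran-7-yl]-2-methylbutan-1-one | C=C(C)[C@@H]1Cc2c(OCOC)cc(OCOC)c(C(=O)[C@@H](C)CC)c2O1 | intermediate
19 | (2S)-1-[(2S)-4,6-dihydroxy-2-(prop-1-en-2-yl)-2,3-dihydro-1-benzofuran-7-yl]-2-methylbutan-1-one | C=C(C)[C@@H]1Cc2c(O)cc(O)c(C(=O)[C@@H](C)CC)c2O1 | intermediate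
20 | pentan-3-one | CCC(=O)CC | starting material
21 | 3-(trimethylsilyloxy)pent-2-ene (E/Z mixture) | CC=C(CC)O[Si](C)(C)C | intermediate
22 | malonyl dichloride | O=C(Cl)CC(=O)Cl | starting material
23 | 4-methyl-3,5-dioxoheptanoyl chloride (not isolated) | CCC(=O)C(C)C(=O)CC(=O)Cl | intermediate
24 | 6-ethyl-4-hydroxy-5-methyl-2H-pyran-2-one | CCc1oc(=O)cc(O)c1C | intermediate
25 | 3-[(dimethylamino)methyl]-6-ethyl-4-hydroxy-5-methyl-2H-pyran-2-one (not isolated) | CCc1oc(=O)c(CN(C)C)c(O)c1C | intermediate
26 | 6-ethyl-5-methyl-3-methylidenepyran-2,4-dione (not isolated) | C=C1C(=O)OC(CC)=C(C)C1=O | intermediate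
27 | 3-({(2S)-4,6-dihydroxy-7-[(2S)-2-methylbutanoyl]-2-(prop-1-en-2-yl)-2,3-dihydro-1-benzofuran-5-yl}methyl)-6-ethyl-4-hydroxy-5-methyl-2H-pyran-2-one | C=C(C)[C@@H]1Cc2c(O)c(Cc3c(O)c(C)c(CC)oc3=O)c(O)c(C(=O)[C@@H](C)CC)c2O1 | target

Total step count: 15
Longest linear sequence: 12 (steps 1–9, 11, 12, 15)

Steps most likely to fail

1. Step 6.
- What may go wrong: oxidative addition at the electron-rich, doubly ortho-oxygenated C–Br bond is slow, and the secondary ether lacks gem-dialkyl compression. Hydrodebromination or palladation of a more remote methyl group may therefore outrun cleavage of the wanted C–H bond.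
- Fallback: it sets out from 3 and comes back at 9. It forms O1–C2 in place of C3a–C3 and takes the configuration from a catalyst in place of the chiral pool.
 - Double lithiation of 3 (n-BuLi, 2.1 equiv, THF, −78 °C; O–H deprotonation, then Br–Li exchange) and C-alkylation with prenyl bromide should give 3,5-bis(methoxymethoxy)-2-(3-methylbut-2-en-1-yl)phenol F1.
 - TBSCl/imidazole converts it into tert-butyl[3,5-bis(methoxymethoxy)-2-(3-methylbut-2-en-1-yl)phenoxy]dimethylsilane F2.
 - Shi epoxidation follows (Oxone, K2CO3 buffer). The ketone antipode is chosen for the R-epoxide, which by the spiro model is the D-fructose-derived one. This should give tert-butyl[2-{[(2R)-3,3-dimethyloxiran-2-yl]methyl}-3,5-bis(methoxymethoxy)phenoxy]dimethylsilane F3.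
 - TBAF then frees the phenoxide, which opens the oxirane 5-exo-tet at its secondary carbon with inversion to 2-[(2S)-4,6-bis(methoxymethoxy)-2,3-dihydro-1-benzofuran-2-yl]propan-2-ol F4.
 - Silylation as in step 5 leads to 9.

2. Step 15.
- What may go wrong: either partner may condense with itself through the one-carbon unit, and retro-Mannich exchange may scramble the bridge. Both would compete with the cross-coupling.
- Fallback: it sets out from 19 and comes back at 27, with the roles of the two partners reversed and the one-carbon unit fixed in a separate step.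
 - Compound 19 alone is aminomethylated at C5 with Eschenmoser's salt (CH2Cl2, rt).
 - (2S)-1-{(2S)-5-[(dimethylamino)methyl]-4,6-dihydroxy-2-(prop-1-en-2-yl)-2,3-dihydro-1-benzofuran-7-yl}-2-methylbutan-1-one F5 is isolated, so no free formaldehyde equivalent is left when the pyrone is added.
 - Heating F5 with 24 in dioxane expels the amine. The C5-methylidene ortho-quinone methide F6 formed in this way is captured by C3 of the pyrone to give 27.

3. Step 11.
- What may go wrong: proton transfer from the α-C–H of the branched amide to the doubly ortho-substituted aryllithium, or base-induced breakdown of the N–OMe group, may outrun carbonyl addition. The arylmetal would then be lost and the α-stereocentre eroded.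
- Fallback: it sets out from 16 and 13 and comes back at 18.
 - DIBAL-H (THF, −78 °C) reduces 16 to (S)-2-methylbutanal F7, which is used crude and cold.
 - Aryllithium 17, generated from 13 as before, adds to this smaller and far more electrophilic carbonyl group.
 - The product is (2S)-1-[(2S)-4,6-bis(methoxymethoxy)-2-(prop-1-en-2-yl)-2,3-dihydro-1-benzofuran-7-yl]-2-methylbutan-1-ol F8, formed as a mixture of epimers at the new carbinol carbon.
 - The mixture is of no consequence, because Dess–Martin periodinane (NaHCO3, CH2Cl2) oxidises it to 18 under non-basic conditions.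

Further compounds
F1 | step 6 | 3,5-bis(methoxymethoxy)-2-(3-methylbut-2-en-1-yl)phenol | CC(C)=CCc1c(O)cc(OCOC)cc1OCOC
F2 | step 6 | tert-butyl[3,5-bis(methoxymethoxy)-2-(3-methylbut-2-en-1-yl)phenoxy]dimethylsilane | CC(C)=CCc1c(O[Si](C)(C)C(C)(C)C)cc(OCOC)cc1OCOC
F3 | step 6 | tert-butyl[2-{[(2R)-3,3-dimethyloxiran-2-yl]methyl}-3,5-bis(methoxymethoxy)phenoxy]dimethylsilane | CC1(C)O[C@@H]1Cc2c(O[Si](C)(C)C(C)(C)C)cc(OCOC)cc2OCOC
F4 | step 6 | 2-[(2S)-4,6-bis(methoxymethoxy)-2,3-dihydro-1-benzofuran-2-yl]propan-2-ol | CC(C)(O)[C@@H]1Cc2c(OCOC)cc(OCOC)cc2O1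
F5 | step 15 | (2S)-1-{(2S)-5-[(dimethylamino)methyl]-4,6-dihydroxy-2-(prop-1-en-2-yl)-2,3-dihydro-1-benzofuran-7-yl}-2-methylbutan-1-one | C=C(C)[C@@H]1Cc2c(O)c(CN(C)C)c(O)c(C(=O)[C@@H](C)CC)c2O1
F6 | step 15 | C5-methylidene ortho-quinone methide derived from F5 | C=C(C)[C@@H]1CC2=C(O1)C(C(=O)[C@@H](C)CC)=C(O)C(=C)C2=O
F7 | step 11 | (S)-2-methylbutanal | O=C[C@@H](C)CC
F8 | step 11 | (2S)-1-[(2S)-4,6-bis(methoxymethoxy)-2-(prop-1-en-2-yl)-2,3-dihydro-1-benzofuran-7-yl]-2-methylbutan-1-ol (both carbinol epimers) | C=C(C)[C@@H]1Cc2c(OCOC)cc(OCOC)c(C(O)[C@@H](C)CC)c2O1
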